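1. Blue gave 32.2% and violet 11.0% at 25.0 min, on 4.00 times the free catalyst, so the catalyst charge was a number I needed well. I read an order of 0.775 from these two runs.

| flask | starting material | solid reagent | free catalyst | remark | time |
|---|---|---|---|---|---|
| violet | 0.050 M | 0.065 M | 0.25 mM | run made earlier |  |
| blue | 0.050 M | 0.065 M | 1 mM | run made earlier |  |
| ochre | 0.025 M | 0.065 M | 0.50 mM | run made earlier |  |
| flask | 0.050 M | 0.0650 M | 0.50 mM |  | 25 min |

| run | time / min | product / % |
|---|---|---|
| violet | 4.00 | 1.4 |
| violet | 8.00 | 2.9 |
| violet | 10.0 | 4.0 |
| violet | 15.0 | 7.1 |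
| violet | 20.0 | 8.7 |
| violet | 25.0 | 11.0 |
| blue | 4.00 | 5.6 |
| blue | 8.00 | 11.3 |
| blue | 10.0 | 14.2 |
| blue | 15.0 | 20.3 |
| blue | 20.0 | 26.5 |
| blue | 25.0 | 32.2 |
| ochre | 5.00 | 5.1 |
| ochre | 10.0 | 10.5 |
| ochre | 15.0 | 15.2 |
| ochre | 20.0 | 20.1 |
| ochre | 25.0 | 24.2 |

(scatter of a reading: 0.3 percentage points)

- solid, in amounts per volume of the solution: solid reagent
- the analysis behind the earlier runs scatters by 0.3 percentage points, standard deviation
- steps under discussion: partner + free catalyst <-> catalyst intermediate A; starting material + catalyst intermediate A <-> catalyst intermediate B; catalyst intermediate B -> catalyst intermediate C; catalyst intermediate C -> free catalyst + product; solid reagent <-> partner; 2 free catalyst <-> resting dimer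
- at the start none of the solid reagent is in solution

1. how much product there is at 25 min, in percent of the starting material charged
2. concentration of partner in solution at 25 min, in percent of saturation

2. From violet, that order gave my own estimate for the flask: 18.8% of the starting material.

3. The clock mattered more than the catalyst: blue rose from 14.2% at 10.0 min to 32.2% at 25.0 min, an order in time of 0.894, so I ranked the clock first and the catalyst second. Starting material came after them: ochre, with half the charge, read 24.2% on the flask's catalyst, against my 18.8%, a smaller order of 0.363 in size.

4. The steps spend one partner per product. I therefore defined the solid share, the fraction of the solid charge that the product made so far has consumed. For the flask I got 14.5%, and because this is well below one, I did not need the solid charge closely.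

5. The forecast said 19.2% (17.8% to 20.6%), a little above my figure, and 90% of saturation (65% to 99%), since “partner should sit close to saturation”.

6. The flask gave 19.3% and 98.9% of saturation.

    partner + free catalyst ⇌ catalyst intermediate A (K = 48.0 M⁻¹, k = 2.12 M⁻¹ s⁻¹)
    starting material + catalyst intermediate A ⇌ catalyst intermediate B (K = 7.40 M⁻¹, k = 3.82 M⁻¹ s⁻¹)
    catalyst intermediate B → catalyst intermediate C (k = 0.211 s⁻¹)
    catalyst intermediate C → free catalyst + product (k = 1.34 s⁻¹)
    solid reagent ⇌ partner, rate k5*(cs5 - [partner]) while solid is left; crystals form when [partner] > cs5 (solubility = 25.0 mM, k = 0.0220 s⁻¹)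
    2 free catalyst ⇌ resting dimer (K = 1200 M⁻¹, k = 1.53 M⁻¹ s⁻¹)

The flask's solid share came to 14.9%, with 46.8% of the solid reagent still solid at 25.0 min. A neighbouring flask held 0.016 M of solid reagent, 0.320 equiv, which made it the limiting reagent. My estimate put its share at 58.8%, but it gave 12.1%, a share of 37.7%. At 25.0 min its solid stood at 0% and its partner at 0.00990 M, with catalyst intermediate A at 12.1% of the catalyst charged, against 26.3% in the flask.

The data come from a simulation from invented constants; scatter was added.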